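## Retrosynthetic overview
1. The 14-membered carbocycle is the last ring formed. It is closed at C1=C2 by an intramolecular Horner–Wadsworth–Emmons reaction of an epoxy aldehyde with an α-isopropyl β-ketophosphonate, and desilylation then gives the target.
2. The cis-oxirane is the first ring formed, by Sharpless epoxidation of a (Z)-allylic alcohol. The C6–C7 bond comes from a B-alkyl Suzuki coupling of a (Z)-dienol with a (Z)-β-iodoenone.
3. Key disconnection: C2–C6 and the C4 methyl group are the six carbons of 4-picoline. Zincke ring opening and a thermal pericyclic cascade unzip the symmetric ring into a (Z)-dienamide, so the ring fixes the C3=C4 geometry that becomes the cis-epoxide.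
4. The (Z)-C7=C8(CH2OH)–C9=O unit comes from an iodide-triggered allenolate aldol of an ethynyl ketone with formaldehyde.
5. C12 and C13 are set by a catalytic syn-crotylboration of ethyl glyoxylate. C9 comes from CO (hydroformylation), and C1 with its isopropyl group from diethyl isobutylphosphonate.

Assumption: (Z)-crotylboronic acid pinacol ester, diethyl isobutylphosphonate, (S)-TRIP and BIPHEPHOS are bought. Atom labels follow cembrane numbering: C1 carries the isopropyl group, C14 is the ketone next to it, and C19 is the CH2OH carbon.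

## Route

Step 1
Reactants: 1 4-methylpyridine
Product: 4 (2E,4E)-3-methyl-5-(morpholin-4-yl)penta-2,4-dienal, via Zincke salt 2 (not isolated), via pentadienylidene iminium chloride 3 (not isolated)
Conditions: 1-chloro-2,4-dinitrobenzene, acetone, reflux; then morpholine (2.2 equiv), EtOH, 0 °C to rt; then aq NaOH, rt
Reagents that add atoms: morpholine (C1COCCN1); water (O)
Why: Zincke reaction: N-arylation makes the ring electrophilic, morpholine adds next to nitrogen, the dihydropyridine opens electrocyclically, and hydrolysis of either of the two equivalent iminium ends gives one push-pull dienal with no regiochemical issue.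

Step 2
Reactants: 4 (2E,4E)-3-methyl-5-(morpholin-4-yl)penta-2,4-dienal
Product: 5 (2Z)-3-methyl-1-(morpholin-4-yl)penta-2,4-dien-1-one
Conditions: 1,2-dichlorobenzene (0.05 M), 200 °C, sealed tube or microwave, 1–2 h
Reagents that add atoms: none
Why: Thermal pericyclic cascade of a 5-aminopenta-2,4-dienal (E/Z isomerisation, 6π oxa-electrocyclisation to the 2-amino-2H-pyran, 1,5-hydrogen shift, 6π ring opening); C3=C4 is a ring bond of the pyran, so the carbonyl carbon C2 and the vinyl carbon C5 emerge cis (Z).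

Step 3
Reactants: 5 (2Z)-3-methyl-1-(morpholin-4-yl)penta-2,4-dien-1-one
Product: 7 (2Z)-3-methylpenta-2,4-dien-1-ol, via dienal 6 (not isolated)
Conditions: iBu2AlH (1.2 equiv), THF, −78 °C; then MeOH, NaBH4, −78 to −20 °C
Reagents that add atoms: none
Why: Morpholine amides stop at the tetrahedral aluminate (Weinreb-type partial reduction), and the Z-enal released on quench is reduced 1,2 at once by NaBH4 before it can isomerise or close to the pyran.

Step 4
Reactants: 8 ethyl glyoxylate, 9 (Z)-crotylboronic acid pinacol ester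
Product: 10 ethyl (2S,3R)-2-hydroxy-3-methylpent-4-enoate
Conditions: (S)-TRIP (5 mol%), 4 Å MS, toluene, −78 to −40 °C; aq work-up
Reagents that add atoms: none
Why: Chiral phosphoric acid catalysed crotylboration through a closed chair transition state; the Z-crotyl geometry gives the syn C12/C13 pair and the (S)-acid directs attack to the Si face of the aldehyde, which gives (2S,3R).

Step 5
Reactants: 10 ethyl (2S,3R)-2-hydroxy-3-methylpent-4-enoate
Product: 11 ethyl (2S,3R)-2-[(tert-butyldimethylsilyl)oxy]-3-methylpent-4-enoate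
Conditions: TBSCl, imidazole, DMF, rt
Reagents that add atoms: tert-butyldimethylsilyl chloride (CC(C)(C)[Si](C)(C)Cl)
Why: Standard silylation of the C13 alcohol, which keeps the later organometallic, oxidation and base steps away from the α-hydroxy carbonyl unit without touching either stereocenter.

Step 6
Reactants: 11 ethyl (2S,3R)-2-[(tert-butyldimethylsilyl)oxy]-3-methylpent-4-enoate
Product: 12 ethyl (2S,3R)-2-[(tert-butyldimethylsilyl)oxy]-3-methyl-6-oxohexanoate
Conditions: Rh(acac)(CO)2 (1 mol%), BIPHEPHOS (2 mol%), CO/H2 (1:1, 10 bar), toluene, 60 °C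
Reagents that add atoms: carbon monoxide ([C-]#[O+])
Why: Linear-selective hydroformylation; the wide-bite-angle bisphosphite and the allylic branch at C12 both steer the formyl group (C9) to the terminal carbon, and the neutral conditions leave C12 and C13 intact.

Step 7
Reactants: 12 ethyl (2S,3R)-2-[(tert-butyldimethylsilyl)oxy]-3-methyl-6-oxohexanoate, 13 diethyl isobutylphosphonate
Product: 15 diethyl [(5S,6R)-5-[(tert-butyldimethylsilyl)oxy]-9-hydroxy-2,6-dimethyl-4-oxoundec-10-yn-3-yl]phosphonate (epimers at C3 and C9 of this chain), via propargylic alcohol ester 14 (not isolated)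
Conditions: HC≡CMgBr (1.05 equiv), THF, −78 °C; then 13/n-BuLi (3.5 equiv, premixed at −78 °C), −78 to −30 °C; aq NH4Cl
Reagents that add atoms: ethynylmagnesium bromide (C#C[Mg]Br)
Why: The Grignard reagent adds only to the aldehyde at −78 °C, and the resulting alkoxide keeps C9 at the alcohol level while the lithiated phosphonate acylates at the ester (Corey–Kwiatkowski β-ketophosphonate synthesis), so no ketone is present to compete; the two new centers are both lost later.

Step 8
Reactants: 15 diethyl [(5S,6R)-5-[(tert-butyldimethylsilyl)oxy]-9-hydroxy-2,6-dimethyl-4-oxoundec-10-yn-3-yl]phosphonate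
Product: 16 diethyl [(5S,6R)-5-[(tert-butyldimethylsilyl)oxy]-2,6-dimethyl-4,9-dioxoundec-10-yn-3-yl]phosphonate
Conditions: Dess–Martin periodinane, CH2Cl2, 0 °C
Reagents that add atoms: none
Why: Dess–Martin oxidation of the propargylic alcohol gives the terminal ynone under near-neutral conditions that spare the silyl ether and the ketophosphonate.

Step 9
Reactants: 16 diethyl [(5S,6R)-5-[(tert-butyldimethylsilyl)oxy]-2,6-dimethyl-4,9-dioxoundec-10-yn-3-yl]phosphonate
Product: 18 diethyl [(5S,6R,10Z)-5-[(tert-butyldimethylsilyl)oxy]-10-{[(tert-butyldimethylsilyl)oxy]methyl}-11-iodo-2,6-dimethyl-4,9-dioxoundec-10-en-3-yl]phosphonate, via hydroxymethyl iodoenone 17 (not isolated)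
Conditions: MgI2 (1.3 equiv), monomeric CH2O (CH2Cl2 solution, 3 equiv), CH2Cl2, 0 °C; then 2,6-lutidine, TBSOTf, −78 °C
Reagents that add atoms: magnesium iodide ([Mg+2].[I-].[I-]); formaldehyde (C=O); tert-butyldimethylsilyl triflate (CC(C)(C)[Si](C)(C)OS(=O)(=O)C(F)(F)F)
Why: β-Iodo Morita–Baylis–Hillman reaction: iodide adds 1,4 to the Mg-activated ynone and the allenolate takes up formaldehyde on the face away from iodine, so iodine ends up cis to the acyl group (Z), which is the geometry C6 must have relative to C9; the alkoxide is silylated in the same flask.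

Step 10
Reactants: 7 (2Z)-3-methylpenta-2,4-dien-1-ol, 18 diethyl [(5S,6R,10Z)-5-[(tert-butyldimethylsilyl)oxy]-10-{[(tert-butyldimethylsilyl)oxy]methyl}-11-iodo-2,6-dimethyl-4,9-dioxoundec-10-en-3-yl]phosphonate
Product: 20 diethyl [(5S,6R,10Z,14Z)-5-[(tert-butyldimethylsilyl)oxy]-10-{[(tert-butyldimethylsilyl)oxy]methyl}-16-hydroxy-2,6,14-trimethyl-4,9-dioxohexadeca-10,14-dien-3-yl]phosphonate, via bis-boron adduct 19 (not isolated)
Conditions: 7, 9-BBN-H (2.1 equiv), THF, 0 °C to rt; then aq Cs2CO3, 18, Pd(dppf)Cl2 (5 mol%), AsPh3, DMF, rt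
Reagents that add atoms: none
Why: 9-BBN attacks only the monosubstituted vinyl end of the diene, the aqueous base destroys leftover B–H before the ketones arrive, and the B-alkyl Suzuki–Miyaura coupling replaces iodine with retention, so both Z alkenes are carried over.

Step 11
Reactants: 20 diethyl [(5S,6R,10Z,14Z)-5-[(tert-butyldimethylsilyl)oxy]-10-{[(tert-butyldimethylsilyl)oxy]methyl}-16-hydroxy-2,6,14-trimethyl-4,9-dioxohexadeca-10,14-dien-3-yl]phosphonate
Product: 21 the (14R,15S)-14,15-epoxide of 20 (a (2S,3R)-2,3-epoxy alcohol, cis-oxirane)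
Conditions: Ti(OiPr)4 (2.0 equiv), L-(+)-diethyl tartrate (2.4 equiv), t-BuOOH, 4 Å MS, CH2Cl2, −20 °C
Reagents that add atoms: tert-butyl hydroperoxide (CC(C)(C)OO)
Why: Sharpless asymmetric epoxidation acts only on the allylic-alcohol alkene (the enone alkene is electron-poor and has no free OH); L-(+)-tartrate gives the (2S,3R) epoxy alcohol from this nerol-type Z alkene, the syn addition makes the oxirane cis, and the extra Ti(OiPr)4 covers what the ketophosphonate binds.

Step 12
Reactants: 21 the (14R,15S)-14,15-epoxide of 20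
Product: 23 13,19-bis-O-(tert-butyldimethylsilyl) ether of the target, via epoxy aldehyde 22 (not isolated)
Conditions: Dess–Martin periodinane, CH2Cl2, 0 °C; filter; then slow addition to LiCl, DBU, MeCN (0.001 M), rt
Reagents that add atoms: none
Why: Dess–Martin oxidation followed by a Masamune–Roush intramolecular Horner–Wadsworth–Emmons reaction at high dilution; reversible addition of the stabilised α-branched ketophosphonate leads to the E-enone with the acyl group trans to C3, and the mild base spares C13 and the epoxide.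

Step 13
Reactants: 23 13,19-bis-O-(tert-butyldimethylsilyl) ether of the target
Product: 24 target, (1E,3S,4R,7Z,12R,13S)-3,4-epoxy-13,19-dihydroxycembra-1,7-diene-9,14-dione
Conditions: Bu4NF/AcOH (1:1, 4 equiv), THF, 0 °C to rt
Reagents that add atoms: none
Why: Buffered fluoride desilylation removes both silyl ethers without the acid that would open the vinyl epoxide or the free base that would epimerise C13.

## Compound list
1 | 4-methylpyridine | Cc1ccncc1 | starting material
2 | 1-(2,4-dinitrophenyl)-4-methylpyridinium chloride | Cc1cc[n+](cc1)-c1ccc(cc1[N+](=O)[O-])[N+](=O)[O-].[Cl-] | intermediate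
3 | 4-[(2E,4E)-3-methyl-5-(morpholin-4-yl)penta-2,4-dienylidene]morpholin-4-ium chloride | CC(/C=C/N1CCOCC1)=C\C=[N+]1CCOCC1.[Cl-] | intermediate
4 | (2E,4E)-3-methyl-5-(morpholin-4-yl)penta-2,4-dienal | O=C/C=C(C)/C=C/N1CCOCC1 | intermediate
5 | (2Z)-3-methyl-1-(morpholin-4-yl)penta-2,4-dien-1-one | O=C(N1CCOCC1)/C=C(C)\C=C | intermediate
6 | (2Z)-3-methylpenta-2,4-dienal | O=C/C=C(C)\C=C | intermediate
7 | (2Z)-3-methylpenta-2,4-dien-1-ol | OC/C=C(C)\C=C | intermediate
8 | ethyl glyoxylate | CCOC(=O)C=O | starting material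
9 | (Z)-crotylboronic acid pinacol ester | C/C=C\CB1OC(C)(C)C(C)(C)O1 | starting material
10 | ethyl (2S,3R)-2-hydroxy-3-methylpent-4-enoate | C=C[C@@H](C)[C@H](O)C(=O)OCC | intermediate
11 | ethyl (2S,3R)-2-[(tert-butyldimethylsilyl)oxy]-3-methylpent-4-enoate | C=C[C@@H](C)[C@H](O[Si](C)(C)C(C)(C)C)C(=O)OCC | intermediate
12 | ethyl (2S,3R)-2-[(tert-butyldimethylsilyl)oxy]-3-methyl-6-oxohexanoate | O=CCC[C@@H](C)[C@H](O[Si](C)(C)C(C)(C)C)C(=O)OCC | intermediate
13 | diethyl isobutylphosphonate | CCOP(=O)(CC(C)C)OCC | starting material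
14 | ethyl (2S,3R)-2-[(tert-butyldimethylsilyl)oxy]-6-hydroxy-3-methyloct-7-ynoate (C6 epimers) | C#CC(O)CC[C@@H](C)[C@H](O[Si](C)(C)C(C)(C)C)C(=O)OCC | intermediate
15 | diethyl [(5S,6R)-5-[(tert-butyldimethylsilyl)oxy]-9-hydroxy-2,6-dimethyl-4-oxoundec-10-yn-3-yl]phosphonate | C#CC(O)CC[C@@H](C)[C@H](O[Si](C)(C)C(C)(C)C)C(=O)C(C(C)C)P(=O)(OCC)OCC | intermediate
16 | diethyl [(5S,6R)-5-[(tert-butyldimethylsilyl)oxy]-2,6-dimethyl-4,9-dioxoundec-10-yn-3-yl]phosphonate | C#CC(=O)CC[C@@H](C)[C@H](O[Si](C)(C)C(C)(C)C)C(=O)C(C(C)C)P(=O)(OCC)OCC | intermediate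
17 | diethyl [(5S,6R,10Z)-5-[(tert-butyldimethylsilyl)oxy]-10-(hydroxymethyl)-11-iodo-2,6-dimethyl-4,9-dioxoundec-10-en-3-yl]phosphonate | I/C=C(/CO)C(=O)CC[C@@H](C)[C@H](O[Si](C)(C)C(C)(C)C)C(=O)C(C(C)C)P(=O)(OCC)OCC | intermediate
18 | diethyl [(5S,6R,10Z)-5-[(tert-butyldimethylsilyl)oxy]-10-{[(tert-butyldimethylsilyl)oxy]methyl}-11-iodo-2,6-dimethyl-4,9-dioxoundec-10-en-3-yl]phosphonate | I/C=C(/CO[Si](C)(C)C(C)(C)C)C(=O)CC[C@@H](C)[C@H](O[Si](C)(C)C(C)(C)C)C(=O)C(C(C)C)P(=O)(OCC)OCC | intermediate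
19 | 9-[(3Z)-5-(9-borabicyclo[3.3.1]nonan-9-yloxy)-3-methylpent-3-enyl]-9-borabicyclo[3.3.1]nonane | C/C(CCB1C2CCCC1CCC2)=C/COB1C2CCCC1CCC2 | intermediate
20 | diethyl [(5S,6R,10Z,14Z)-5-[(tert-butyldimethylsilyl)oxy]-10-{[(tert-butyldimethylsilyl)oxy]methyl}-16-hydroxy-2,6,14-trimethyl-4,9-dioxohexadeca-10,14-dien-3-yl]phosphonate | OC/C=C(C)\CC/C=C(/CO[Si](C)(C)C(C)(C)C)C(=O)CC[C@@H](C)[C@H](O[Si](C)(C)C(C)(C)C)C(=O)C(C(C)C)P(=O)(OCC)OCC | intermediate
21 | (14R,15S)-14,15-epoxide of 20 | OC[C@@H]1O[C@]1(C)CC/C=C(/CO[Si](C)(C)C(C)(C)C)C(=O)CC[C@@H](C)[C@H](O[Si](C)(C)C(C)(C)C)C(=O)C(C(C)C)P(=O)(OCC)OCC | intermediate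
22 | epoxy aldehyde from 21 ((2R,3R)-oxirane-2-carbaldehyde terminus) | O=C[C@@H]1O[C@]1(C)CC/C=C(/CO[Si](C)(C)C(C)(C)C)C(=O)CC[C@@H](C)[C@H](O[Si](C)(C)C(C)(C)C)C(=O)C(C(C)C)P(=O)(OCC)OCC | intermediate
23 | 13,19-bis-O-(tert-butyldimethylsilyl) ether of the target | CC(C)/C1=C\[C@@H]2O[C@]2(C)CC/C=C(/CO[Si](C)(C)C(C)(C)C)C(=O)CC[C@@H](C)[C@H](O[Si](C)(C)C(C)(C)C)C1=O | intermediate
24 | (1E,3S,4R,7Z,12R,13S)-3,4-epoxy-13,19-dihydroxycembra-1,7-diene-9,14-dione | CC(C)/C1=C\[C@@H]2O[C@]2(C)CC/C=C(/CO)C(=O)CC[C@@H](C)[C@H](O)C1=O | target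

## Step count and risks
Total step count: 13. Longest linear sequence: 10 (steps 4 to 13).

**Step 2, thermal cascade.** The 3-methyl aminodienal may char at 200 °C or give E/Z mixtures. The fallback gives up the rearrangement. It uses none of 1 to 6; it sets out from purchased (Z)-3-methylpent-2-en-4-yn-1-ol F1. Semi-hydrogenation of F1 (H2, Pd/CaCO3 poisoned with Pb(OAc)2, quinoline, EtOAc) stops at the vinyl group and leaves the existing Z alkene alone. The fallback comes back to the route at 7.

**Step 9, iodide-triggered aldol with formaldehyde.** Formaldehyde may oligomerise or attack the ketophosphonate, and Z/E control may erode. The fallback sets out from 16 and installs the two alkene substituents by two cross-couplings.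
- Anti addition of I2 (CH2Cl2, rt) gives diethyl [(5S,6R,10E)-5-[(tert-butyldimethylsilyl)oxy]-10,11-diiodo-2,6-dimethyl-4,9-dioxoundec-10-en-3-yl]phosphonate F2, in which the terminal iodine is cis to the acyl group.
- The less hindered β-iodide couples first with borane 19 under the conditions of step 10. This gives the α-iodoenone diethyl [(5S,6R,10E,14Z)-5-[(tert-butyldimethylsilyl)oxy]-16-hydroxy-10-iodo-2,6,14-trimethyl-4,9-dioxohexadeca-10,14-dien-3-yl]phosphonate F3.
- A Stille coupling of F3 with tributyl{[(tert-butyldimethylsilyl)oxy]methyl}stannane (Pd2(dba)3, AsPh3, CuI, NMP) brings in C19. The fallback comes back to the route at 20.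

**Step 12, oxidation and ring closure.** The epoxy aldehyde and the resulting γ,δ-epoxy enone may not survive long exposure to base, and the hindered phosphonate reacts slowly. The fallback sets out from 20 and closes the ring before the oxirane exists.
- MnO2 (CH2Cl2) gives the Z-enal, diethyl [(5S,6R,10Z,14Z)-5-[(tert-butyldimethylsilyl)oxy]-10-{[(tert-butyldimethylsilyl)oxy]methyl}-2,6,14-trimethyl-4,9,16-trioxohexadeca-10,14-dien-3-yl]phosphonate F4.
- The same LiCl/DBU high-dilution olefination gives the macrocyclic (1E,3Z,7Z)-trienedione bis-silyl ether F5.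
- The only electron-rich alkene, C3=C4, is then epoxidised with a Shi fructose-derived ketone and Oxone. The catalyst enantiomer is chosen for the 3S,4R face. The fallback comes back to the route at 23.

## Further compounds
F1 | step 2 | (Z)-3-methylpent-2-en-4-yn-1-ol | OC/C=C(C)\C#C
F2 | step 9 | diethyl [(5S,6R,10E)-5-[(tert-butyldimethylsilyl)oxy]-10,11-diiodo-2,6-dimethyl-4,9-dioxoundec-10-en-3-yl]phosphonate | I/C=C(/I)C(=O)CC[C@@H](C)[C@H](O[Si](C)(C)C(C)(C)C)C(=O)C(C(C)C)P(=O)(OCC)OCC
F3 | step 9 | diethyl [(5S,6R,10E,14Z)-5-[(tert-butyldimethylsilyl)oxy]-16-hydroxy-10-iodo-2,6,14-trimethyl-4,9-dioxohexadeca-10,14-dien-3-yl]phosphonate | OC/C=C(C)\CC/C=C(/I)C(=O)CC[C@@H](C)[C@H](O[Si](C)(C)C(C)(C)C)C(=O)C(C(C)C)P(=O)(OCC)OCC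
F4 | step 12 | diethyl [(5S,6R,10Z,14Z)-5-[(tert-butyldimethylsilyl)oxy]-10-{[(tert-butyldimethylsilyl)oxy]methyl}-2,6,14-trimethyl-4,9,16-trioxohexadeca-10,14-dien-3-yl]phosphonate | O=C/C=C(C)\CC/C=C(/CO[Si](C)(C)C(C)(C)C)C(=O)CC[C@@H](C)[C@H](O[Si](C)(C)C(C)(C)C)C(=O)C(C(C)C)P(=O)(OCC)OCC
F5 | step 12 | (1E,3Z,7Z,12R,13S)-13,19-bis[(tert-butyldimethylsilyl)oxy]cembra-1,3,7-triene-9,14-dione | CC(C)/C1=C\C=C(C)/CC/C=C(/CO[Si](C)(C)C(C)(C)C)C(=O)CC[C@@H](C)[C@H](O[Si](C)(C)C(C)(C)C)C1=O
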